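The data were generated by integration with constants of no real substance.

A target half-life of 0.402 min was what I read from the ash run, meaning the time in which substrate at its charged level halves the target if none is made, a pseudo-first-order view of the target's loss.

| setting | ash | elm | larch | theta | eta | gamma | epsilon |
|---|---|---|---|---|---|---|---|
| substrate | 23 mM | 23 mM | 23 mM | 23 mM | 23 mM | 23 mM (fed, over 2.0 min) | 23 mM (in portions, 4, over 2.0 min) |
| reagent | 34.5 mM | 48 mM | 76 mM | 34.5 mM | 34.5 mM (fed, over 2.0 min) | 34.5 mM | 34.5 mM |
| free catalyst | 3.4 mM | 3.4 mM | 3.4 mM | 3.4 mM | 3.4 mM | 3.4 mM | 3.4 mM |
| remark | run made earlier | run made earlier | run made earlier | everything together at the start | all else is in the flask from the start; the feed brings no volume worth counting | all else is in the flask from the start; the feed brings no volume worth counting | first portion at the start, last at 2.0 min |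
| time |  |  |  | 3.0 min | 3.0 min | 3.0 min | 3.0 min |

- ash (time / min: side product / %, target / %, substrate / %): 0.417: 3.0, 3.5, 93.2; 0.833: 8.5, 4.9, 87.6; 1.33: 15.1, 4.7, 77.1; 1.50: 19.7, 6.7, 73.6; 2.00: 24.4, 7.0, 69.3; 2.50: 31.3, 4.0, 62.1; 3.00: 36.8, 4.1, 57.2
- elm (time / min: side product / %, target / %, substrate / %): 0.167: 0.8, 3.3, 96.4; 0.500: 6.9, 5.3, 88.3; 0.833: 12.2, 8.3, 81.7; 1.33: 21.9, 7.4, 70.6; 2.00: 34.8, 8.7, 57.5; 2.50: 39.6, 7.9, 47.3; 3.00: 48.5, 8.1, 44.5
- larch (time / min: side product / %, target / %, substrate / %): 0.250: 1.1, 5.0, 92.1; 0.333: 5.5, 6.2, 88.6; 0.500: 6.9, 9.8, 81.3; 0.833: 15.6, 14.4, 70.8; 1.33: 31.5, 14.4, 55.1; 2.00: 47.1, 17.1, 36.9; 3.00: 61.4, 17.4, 19.0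

(scatter of a reading: 1 percentage point)

- a species is counted by the substrate in it: one side product counts as two
- what may be going on: substrate + reagent + free catalyst -> target + free catalyst; free catalyst -> spent catalyst; substrate + target -> side product

- the flask with the highest amount of side product, in percent of the substrate charged ("all alike" if they lie within 1.5 percentage points) (theta / eta / gamma / epsilon / all alike)
- final side product, as a percentage of the substrate charged, in theta
- final side product, as a percentage of the substrate charged, in eta
- final side product, as a percentage of the substrate charged, in gamma
- final side product, as a percentage of the substrate charged, in epsilon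

I took it from the side product's gain between 0.833 min and 3.00 min, beside the mean target standing in those readings, remembering that one side product counts as two, and I referred it to the charged substrate through the mean of the substrate readings at those two times. So 3.0 min held 7.46 such half-lives, the target in ash ended at 4.1%, and I took side product in theta to follow the target made. I then turned the question round: theta, which repeats ash and so should reach about 36.8%, would lose its lead if a feed cost less than the margin, which at ash's mean pace is 0.122 min of making. But in that time gamma's feed brought 1.41 mM, and at that substrate level the half-life reckoned out to 6.58 min, longer than the run. Epsilon's first portion gives 1.61 min, longer than that allowance. Eta starts without its reagent, and larch, which differs from ash by its reagent charge, ended with more side product than ash. I expected theta, without figures of my own for the feeds.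

The forecast said theta, with 37%, 20.5%, 24% and 25% for theta, eta, gamma and epsilon, arguing of eta that “reagent stays low early, so little target forms”.

The flasks gave theta, with 37.4%, 21.2%, 30.1% and 31.4%.

    substrate + reagent + free catalyst → target + free catalyst, rate k1*[substrate]*[reagent]*[free catalyst]/(1 + ([substrate]/sat1)) (2.79 mM, k = 174 /M²/s)
    free catalyst → spent catalyst (k = 0.00465 /s)
    substrate + target → side product (k = 1.22 /M/s)

Gamma and epsilon ended above the forecast by 6.1 percentage points and 6.4 points. Crowding of the making step by substrate was the largest single effect on the gap between theta and eta: a run with that crowding taken away shrank the gap from 16 points to 4.4 points. The neighbour of theta with 2.0 mM of free catalyst had the same substrate charge, hence the same half-life of 0.402 min, shorter than its 3.0 min, so I let side product follow the target made and scaled theta's side product by catalyst, which gave me 22.0%; the computed value is 24.1%.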